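Monomer in chains is what this flask is meant to make, and the meeting took up how much stands at the asked time and how long the chains are.

| setting | spring | midnight | dusk | flask |
|---|---|---|---|---|
| free monomer | 0.82 M | 0.82 M | 1.6 M | 0.82 M |
| pre-initiator | 12 mM | 19 mM | 25 mM | 25 mM |
| remark | run made earlier | run made earlier | run made earlier |  |
| time |  |  |  | 20 h |

- spring (time / h: monomer in chains / %, free monomer / %): 1.33: 0, 100.3; 4.00: 0.5, 98.7; 8.00: 6.5, 94.6; 12.0: 16.4, 84.1; 15.0: 27.1, 72.4
- midnight (time / h: monomer in chains / %, free monomer / %): 1.33: 0, 99.7; 2.50: 0, 100.2; 5.00: 2.1, 98.4; 8.00: 9.2, 91.1; 15.0: 39.6, 61.1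
- dusk (time / h: monomer in chains / %, free monomer / %): 1.33: 0.9, 99.8; 2.50: 0.7, 99.2; 5.00: 6.1, 94.6; 8.00: 19.3, 81.2; 15.0: 63.2, 37.2

(standard deviation of a reading: 0.5 percentage points)

- the average divides the monomer in chains by the number of chains begun, living and dead together
- the earlier runs do not show the number of chains; that part of a forecast is a guess

- average number of monomer units in a chain (chains begun, living or dead) at 20 h
- part of the free monomer that has reacted at 20 h

I proposed counting turnovers, a turnover count being the natural logarithm of the free monomer charged over the free monomer left. At 15.0 h, the spring and midnight runs, charged alike in free monomer, read 0.323 and 0.493. That is a ratio of 1.53 against 1.58 in pre-initiator charge, so I scaled the count with that charge. The midnight run read 0.0932 at 8.00 h, which makes the count grow as time to the power 2.65, a reading with its scatter. Scaled both ways, my estimate of the flask's turnover count at 20 h is 1.39, which as an estimate means 75.1% reacted. I left the chain average open.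

The forecaster read an induction period from the runs and gave 70% reacted, which differs from my figure, and a chain average of 50, adding: “The chain count is a guess”.

    free monomer + initiator → living end + monomer in chains (k = 0.00130 L mol⁻¹ min⁻¹)
    free monomer + living end → monomer in chains + living end, rate k2*[living end]*[free monomer] (k = 0.680 L mol⁻¹ min⁻¹)
    pre-initiator → initiator (k = 4.40 × 10⁻⁴ min⁻¹)

The flask gave 71.0% reacted and a chain average of 175. Of its pre-initiator charge, 59% stood unchanged at 20.0 h, with initiator equal to 27.7% and living ends equal to 13.3% of that same charge. The flask's turnover count came to 1.24 against the 1.39 reckoned. The neighbour charged with 0.10 M of pre-initiator, 4.00 times the flask's charge, reached 3.44 turnovers, 2.78 times the flask's count, with 3.2% of its free monomer left.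

Readings and results were computed for substances that don't exist.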